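## Retrosynthetic overview

- **Feature used:** ring A of the apigenin unit is a phloroglucinol ring. Its C8 carries chroman C8 and lies between C8a (bearing the pyranone oxygen O1) and C7 (OH), with C5 (OH) para to C8. An aryl-substituted ynol ether and a 3-alkoxyvinylketene deliver exactly this pattern.
- **Endgame disconnections:** benzyl and ethyl ethers; ring C of the 5,7-dihydroxyflavone unit (Baker–Venkataraman from the chroman C6 carboxyl); ring C of the apigenin unit (chalcone, iodine–DMSO). The last closure must use the C8a oxygen, because the C5 oxygen is the only one that arrives as an alkyl ether.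
- **Key disconnection:** apigenin ring A goes back to siloxyalkyne 12 and 3-ethoxycyclobutenone 13 (new bonds C8a–C8, C7–C6, C4a–C8a). The biaryl bond is the former aryl–alkyne bond.
- **Precursor:** 12 comes from methyl 4-hydroxybenzoate by isoprene annulation, C8 iodination, Sonogashira coupling, and acetylide oxidation/silylation run on the lithium carboxylate.
- **Ring order:** chroman pyran ring, apigenin ring A, apigenin ring C, ring C of the second flavone. The remaining benzene rings are bought.

Key step: step 6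

Assumption: the target has no stereocentre, and the biaryl axis (three ortho oxygens, one ortho hydrogen) is taken as freely rotating, since the SMILES carries no descriptor.

Design notes:
- Iodine is introduced after the chroman is made.
- The C6 carboxyl group passes the organolithium step as its lithium salt, so it appears in 12 and 18 as the triisopropylsilyl ester.
- Phenols are protected as benzyl ethers, so no hot acid is needed at the end.

## Route

Step 1
Reactants: 1 methyl 4-hydroxybenzoate; 2 isoprene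
Product: 4 methyl 2,2-dimethylchroman-6-carboxylate, via prenylphenol 3 (not isolated)
Conditions: 2 (2.5 equiv, slow addition), Amberlyst 15, heptane–THF, 65 °C
Reagents that add atoms: none
Why: Acid-catalysed phenol–isoprene chroman synthesis (Friedel–Crafts prenylation, then Markovnikov hydroalkoxylation): the attacked carbon is ortho to the hydroxyl and only meta to the ester, prenylphenol 3 closes at once on its tertiary cation, and the halogen is deliberately absent because an ortho iodine would slow the alkylation further and could be lost by protodeiodination.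

Step 2
Reactants: 4 methyl 2,2-dimethylchroman-6-carboxylate
Product: 5 methyl 8-iodo-2,2-dimethylchroman-6-carboxylate
Conditions: NIS (1.1 equiv), CF3CO2H, rt, dark
Reagents that add atoms: N-iodosuccinimide, O=C1CCC(=O)N1I
Why: Electrophilic aromatic iodination with acid-activated NIS: C8 is the only open position ortho to the ring oxygen and is meta to the ester, whereas C5 and C7 are ortho to the ester and meta to the oxygen, so substitution should occur at C8 only.

Step 3
Reactants: 5 methyl 8-iodo-2,2-dimethylchroman-6-carboxylate; 6 ethynyltrimethylsilane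
Product: 7 methyl 2,2-dimethyl-8-[(trimethylsilyl)ethynyl]chroman-6-carboxylate
Conditions: PdCl2(PPh3)2 (2 mol%), CuI (4 mol%), Et3N, THF, 50 °C
Reagents that add atoms: none
Why: Sonogashira coupling of an aryl iodide with a terminal alkyne, which tolerates the ester and meets little steric demand next to the ring oxygen because the incoming group is linear.

Step 4
Reactants: 7 methyl 2,2-dimethyl-8-[(trimethylsilyl)ethynyl]chroman-6-carboxylate
Product: 9 8-ethynyl-2,2-dimethylchroman-6-carboxylic acid, via methyl 8-ethynyl-2,2-dimethylchroman-6-carboxylate 8 (not isolated)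
Conditions: LiOH (4 equiv), THF–MeOH–H2O, 40 °C; then 1 M HCl
Reagents that add atoms: lithium hydroxide, [Li+].[OH-]
Why: Hydroxide first cleaves the alkynyl C–Si bond (protodesilylation) and then saponifies the methyl ester, so one operation gives the terminal alkyne and frees the carboxyl group that is masked as its salt in step 5.

Step 5
Reactants: 9 8-ethynyl-2,2-dimethylchroman-6-carboxylic acid
Product: 12 triisopropylsilyl 2,2-dimethyl-8-[(triisopropylsilyloxy)ethynyl]chroman-6-carboxylate, via dilithium acetylide carboxylate 10 (not isolated), via dilithium ynolate carboxylate 11 (not isolated)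
Conditions: LiN(SiMe3)2 (2.1 equiv), THF, −78 to 0 °C; LiOOt-Bu [t-BuOOH (1.2 equiv, in decane) + LiN(SiMe3)2, THF, −78 °C], then 0 °C, 2 h; i-Pr3SiOTf (2.4 equiv), −78 to 0 °C; cold aq. NaHCO3/pentane work-up, Et3N-deactivated silica
Reagents that add atoms: tert-butyl hydroperoxide, CC(C)(C)OO; triisopropylsilyl trifluoromethanesulfonate, CC(C)[Si](C(C)C)(C(C)C)OS(=O)(=O)C(F)(F)F
Why: Known oxidation of a lithium acetylide by lithium tert-butyl peroxide (oxygen transfer with loss of tert-butoxide) to the lithium ynolate, followed by O-silylation with a bulky silyl triflate whose size favours the ynol ether over the C-silylated ketene; the lithium carboxylate is inert to acetylide, peroxide and ynolate, all of which could attack a methyl ester, and leaves the flask as the silyl ester.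

Step 6
Reactants: 12 triisopropylsilyl 2,2-dimethyl-8-[(triisopropylsilyloxy)ethynyl]chroman-6-carboxylate; 13 3-ethoxycyclobut-2-en-1-one
Product: 18 triisopropylsilyl 8-[4-ethoxy-2-hydroxy-6-(triisopropylsilyloxy)phenyl]-2,2-dimethylchroman-6-carboxylate, via ethoxyvinylketene 14 (not isolated), via vinylcyclobutenone 15 (not isolated), via dienylketene 16 (not isolated), via cyclohexadienone 17 (not isolated)
Conditions: 13 (1.6 equiv, syringe pump), toluene, sealed vessel, 145 °C
Reagents that add atoms: none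
Why: This is a Danheiser benzannulation of a cyclobutenone with a siloxyalkyne: thermal conrotatory four-electron opening of 13 gives ethoxyvinylketene 14, whose ketene C=C bond adds [2+2] to the electron-rich triple bond of 12 to give 4-vinylcyclobutenone 15. A second four-electron opening gives dienylketene 16, and apigenin ring A then closes by six-electron electrocyclisation (bond C4a–C8a) to dienone 17, which tautomerises to phenol 18; the other two new ring bonds, C8a–C8 and C7–C6, come from the [2+2] step, and the biaryl bond is the old aryl–alkyne bond. The selectivity needed is the orientation of the [2+2] addition: the siloxy oxygen makes the aryl-bearing alkyne carbon the nucleophilic end, so it bonds to the electrophilic ketene carbonyl carbon, which places the chroman between the new hydroxyl (C8a) and the silyl ether (C7) and para to the ethoxy group (C5). Because 13 is a vinylogous ester its opening needs more heat than that of 3-alkylcyclobutenones; the triisopropylsilyl ynol ether has no retro-ene path and a slow O-to-C silyl shift, and slow dosing of 13 keeps ketene dimerisation and acylation of the product phenol minor. No stereocentre survives (C4 of 15 is transient), and the silyl ester, the chroman ether and the arene are inert to neutral thermolysis.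

Step 7
Reactants: 18 triisopropylsilyl 8-[4-ethoxy-2-hydroxy-6-(triisopropylsilyloxy)phenyl]-2,2-dimethylchroman-6-carboxylate
Product: 19 8-(4-ethoxy-2,6-dihydroxyphenyl)-2,2-dimethylchroman-6-carboxylic acid
Conditions: n-Bu4NF (3 equiv), THF, 0 °C to rt; then 1 M HCl
Reagents that add atoms: none
Why: Fluoride-induced desilylation cleaves the aryl silyl ether and the silyl ester together, leaving the ethyl ether as the only blocked oxygen of ring A and making the two open ring positions equivalent.

Step 8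
Reactants: 19 8-(4-ethoxy-2,6-dihydroxyphenyl)-2,2-dimethylchroman-6-carboxylic acid
Product: 21 8-(3-acetyl-4-ethoxy-2,6-dihydroxyphenyl)-2,2-dimethylchroman-6-carboxylic acid, via difluoroboron chelate 20 (not isolated)
Conditions: AcOH (large excess), BF3·OEt2, 80 °C; then aq. MeOH, 60 °C
Reagents that add atoms: acetic acid, CC(=O)O
Why: Friedel–Crafts C-acetylation of a phloroglucinol-type ring (any O-acetate moves to carbon by Fries rearrangement under the same conditions): both open positions are equivalent and each lies between a hydroxyl and the ethoxy group, the product is held as chelate 20, which stops a second acylation, and the excess of acetic acid outcompetes the substrate's own less reactive aryl carboxyl group as acyl donor.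

Step 9
Reactants: 21 8-(3-acetyl-4-ethoxy-2,6-dihydroxyphenyl)-2,2-dimethylchroman-6-carboxylic acid
Product: 22 benzyl 8-[3-acetyl-6-(benzyloxy)-4-ethoxy-2-hydroxyphenyl]-2,2-dimethylchroman-6-carboxylate
Conditions: BnBr (2.1 equiv), K2CO3, DMF, rt
Reagents that add atoms: benzyl bromide, BrCc1ccccc1
Why: Williamson alkylation under weak base: the carboxylate and the non-chelated, vinylogously acidic C7 hydroxyl are benzylated, whereas the C8a hydroxyl is hydrogen-bonded to the acetyl group, is shielded by the chroman ring and stays free for the pyranone closure.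

Step 10
Reactants: 22 benzyl 8-[3-acetyl-6-(benzyloxy)-4-ethoxy-2-hydroxyphenyl]-2,2-dimethylchroman-6-carboxylate; 23 4-(benzyloxy)benzaldehyde
Product: 25 8-{6-(benzyloxy)-3-[(E)-3-(4-benzyloxyphenyl)prop-2-enoyl]-4-ethoxy-2-hydroxyphenyl}-2,2-dimethylchroman-6-carboxylic acid, via dipotassium acetophenone carboxylate 24 (not isolated)
Conditions: KOH (20 equiv), EtOH–THF–H2O, rt; then 1 M HCl
Reagents that add atoms: potassium hydroxide, [K+].[OH-]
Why: Claisen–Schmidt condensation of the methyl ketone with a non-enolisable aldehyde gives the E-chalcone by E1cB dehydration under thermodynamic control, and the excess hydroxide saponifies the benzyl ester early in the run, which frees the carboxyl group for step 13.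

Step 11
Reactants: 25 8-{6-(benzyloxy)-3-[(E)-3-(4-benzyloxyphenyl)prop-2-enoyl]-4-ethoxy-2-hydroxyphenyl}-2,2-dimethylchroman-6-carboxylic acid
Product: 27 8-[7-(benzyloxy)-2-(4-benzyloxyphenyl)-5-ethoxy-4-oxo-4H-chromen-8-yl]-2,2-dimethylchroman-6-carboxylic acid, via flavanone acid 26 (not isolated)
Conditions: I2 (0.1 equiv), DMSO, 125 °C
Reagents that add atoms: none
Why: Iodine-catalysed oxidative cyclisation of a 2'-hydroxychalcone in DMSO (oxa-Michael closure to flavanone 26, α-iodination, loss of HI, DMSO as terminal oxidant): only the C8a hydroxyl is free next to the enone carbonyl because the C5 oxygen is ethylated, so the 8-aryl and not the 6-aryl flavone must form.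

Step 12
Reactants: 28 2,4,6-trihydroxyacetophenone
Product: 29 1-[2,4-bis(benzyloxy)-6-hydroxyphenyl]ethanone
Conditions: BnBr (2.05 equiv), K2CO3, DMF, rt to 60 °C
Reagents that add atoms: benzyl bromide, BrCc1ccccc1
Why: Selective Williamson benzylation: one of the two hydroxyls ortho to the acetyl group always stays hydrogen-bonded and unreactive, so two equivalents of benzyl bromide should stop at the dibenzyl ether.

Step 13
Reactants: 27 8-[7-(benzyloxy)-2-(4-benzyloxyphenyl)-5-ethoxy-4-oxo-4H-chromen-8-yl]-2,2-dimethylchroman-6-carboxylic acid; 29 1-[2,4-bis(benzyloxy)-6-hydroxyphenyl]ethanone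
Product: 30 2-acetyl-3,5-bis(benzyloxy)phenyl 8-[7-(benzyloxy)-2-(4-benzyloxyphenyl)-5-ethoxy-4-oxo-4H-chromen-8-yl]-2,2-dimethylchroman-6-carboxylate
Conditions: EDC·HCl (1.5 equiv), DMAP, CH2Cl2, rt
Reagents that add atoms: none
Why: Steglich-type esterification (carbodiimide activation, acyl transfer by DMAP) acylates the chelated phenol of 29 with the unhindered C6 carboxyl group, and neither partner carries another free hydroxyl.

Step 14
Reactants: 30 2-acetyl-3,5-bis(benzyloxy)phenyl 8-[7-(benzyloxy)-2-(4-benzyloxyphenyl)-5-ethoxy-4-oxo-4H-chromen-8-yl]-2,2-dimethylchroman-6-carboxylate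
Product: 31 1-[2,4-bis(benzyloxy)-6-hydroxyphenyl]-3-{8-[7-(benzyloxy)-2-(4-benzyloxyphenyl)-5-ethoxy-4-oxo-4H-chromen-8-yl]-2,2-dimethylchroman-6-yl}propane-1,3-dione
Conditions: KOt-Bu (2.5 equiv), THF, 0 °C to rt; then 1 M HCl
Reagents that add atoms: none
Why: Baker–Venkataraman rearrangement: the ketone enolate attacks the neighbouring aryl ester intramolecularly and the acyl group moves from oxygen to carbon, driven by formation of the stabilised diketonate, while the bulky non-nucleophilic base leaves the finished flavone alone.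

Step 15
Reactants: 31 1-[2,4-bis(benzyloxy)-6-hydroxyphenyl]-3-{8-[7-(benzyloxy)-2-(4-benzyloxyphenyl)-5-ethoxy-4-oxo-4H-chromen-8-yl]-2,2-dimethylchroman-6-yl}propane-1,3-dione
Product: 32 6-[5,7-bis(benzyloxy)-4-oxo-4H-chromen-2-yl]-8-[7-(benzyloxy)-2-(4-benzyloxyphenyl)-5-ethoxy-4-oxo-4H-chromen-8-yl]-2,2-dimethylchroman
Conditions: p-TsOH·H2O (0.2 equiv), toluene, 100 °C
Reagents that add atoms: none
Why: Acid-catalysed cyclodehydration of an o-hydroxyaryl 1,3-diketone (hemiketal formation and loss of water) closes ring C of the second flavone, and catalytic sulfonic acid in toluene should leave the benzyl ethers, the ethyl ether and the chroman untouched.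

Step 16
Reactants: 32 6-[5,7-bis(benzyloxy)-4-oxo-4H-chromen-2-yl]-8-[7-(benzyloxy)-2-(4-benzyloxyphenyl)-5-ethoxy-4-oxo-4H-chromen-8-yl]-2,2-dimethylchroman
Product: 34 6-[7-(benzyloxy)-5-hydroxy-4-oxo-4H-chromen-2-yl]-8-[7-(benzyloxy)-2-(4-benzyloxyphenyl)-5-hydroxy-4-oxo-4H-chromen-8-yl]-2,2-dimethylchroman, via bis(dichloroboron) chelate 33 (not isolated)
Conditions: BCl3 (3 equiv), pentamethylbenzene (3 equiv), CH2Cl2, −78 to 0 °C; then aq. MeOH
Reagents that add atoms: none
Why: Chelation-assisted ether cleavage: BCl3 binds first to the two basic pyranone carbonyls and from there activates only the peri C5 alkoxy groups (one ethyl, one benzyl), limited stoichiometry and low temperature spare the non-chelating tertiary chroman ether, pentamethylbenzene intercepts the benzyl cation, and any extra loss of benzyl groups is harmless because step 17 removes them all.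

Step 17
Reactants: 34 6-[7-(benzyloxy)-5-hydroxy-4-oxo-4H-chromen-2-yl]-8-[7-(benzyloxy)-2-(4-benzyloxyphenyl)-5-hydroxy-4-oxo-4H-chromen-8-yl]-2,2-dimethylchroman
Product: 35 8-[5,7-dihydroxy-2-(4-hydroxyphenyl)-4-oxo-4H-chromen-8-yl]-6-(5,7-dihydroxy-4-oxo-4H-chromen-2-yl)-2,2-dimethylchroman (CNP0127025.0)
Conditions: H2 (1 atm), 10% Pd/C, THF–MeOH, rt
Reagents that add atoms: none
Why: Catalytic hydrogenolysis of aryl benzyl ethers under neutral conditions at one atmosphere should not reduce the flavone C2–C3 double bonds at a useful rate, and it avoids the hot acid that could open the chroman or trigger Wessely–Moser isomerisation of the 8-aryl-5-hydroxyflavone.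

## Compound list

1 | methyl 4-hydroxybenzoate | COC(=O)c1ccc(O)cc1 | starting material
2 | isoprene | C=CC(C)=C | starting material
3 | methyl 4-hydroxy-3-(3-methylbut-2-en-1-yl)benzoate | COC(=O)c1ccc(O)c(CC=C(C)C)c1 | intermediate
4 | methyl 2,2-dimethylchroman-6-carboxylate | COC(=O)c1ccc2OC(C)(C)CCc2c1 | intermediate
5 | methyl 8-iodo-2,2-dimethylchroman-6-carboxylate | COC(=O)c1cc(I)c2OC(C)(C)CCc2c1 | intermediate
6 | ethynyltrimethylsilane | C#C[Si](C)(C)C | starting material
7 | methyl 2,2-dimethyl-8-[(trimethylsilyl)ethynyl]chroman-6-carboxylate | COC(=O)c1cc(C#C[Si](C)(C)C)c2OC(C)(C)CCc2c1 | intermediate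
8 | methyl 8-ethynyl-2,2-dimethylchroman-6-carboxylate | COC(=O)c1cc(C#C)c2OC(C)(C)CCc2c1 | intermediate
9 | 8-ethynyl-2,2-dimethylchroman-6-carboxylic acid | OC(=O)c1cc(C#C)c2OC(C)(C)CCc2c1 | intermediate
10 | lithium 8-(lithioethynyl)-2,2-dimethylchroman-6-carboxylate | [Li+].[Li+].[O-]C(=O)c1cc(C#[C-])c2OC(C)(C)CCc2c1 | intermediate
11 | lithium 8-[(lithiooxy)ethynyl]-2,2-dimethylchroman-6-carboxylate (ynolate) | [Li+].[Li+].[O-]C(=O)c1cc(C#C[O-])c2OC(C)(C)CCc2c1 | intermediate
12 | triisopropylsilyl 2,2-dimethyl-8-[(triisopropylsilyloxy)ethynyl]chroman-6-carboxylate | CC(C)[Si](C(C)C)(C(C)C)OC#Cc1cc(C(=O)O[Si](C(C)C)(C(C)C)C(C)C)cc2CCC(C)(C)Oc12 | intermediate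
13 | 3-ethoxycyclobut-2-en-1-one | CCOC1=CC(=O)C1 | starting material
14 | 3-ethoxybuta-1,3-dien-1-one (ethoxyvinylketene) | C=C(OCC)C=C=O | intermediate
15 | 2-aryl-4-(1-ethoxyvinyl)-3-(triisopropylsilyloxy)cyclobut-2-en-1-one, aryl = 2,2-dimethyl-6-(triisopropylsilyloxycarbonyl)chroman-8-yl, racemic | CCOC(=C)C1C(=O)C(c2cc(C(=O)O[Si](C(C)C)(C(C)C)C(C)C)cc3CCC(C)(C)Oc23)=C1O[Si](C(C)C)(C(C)C)C(C)C | intermediate
16 | 2-aryl-5-ethoxy-3-(triisopropylsilyloxy)hexa-1,3,5-trien-1-one, same aryl, ketene carbon and ethoxyvinyl group cis on C3=C4 | C=C(OCC)/C=C(\C(=C=O)c1cc(C(=O)O[Si](C(C)C)(C(C)C)C(C)C)cc2CCC(C)(C)Oc12)O[Si](C(C)C)(C(C)C)C(C)C | intermediate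
17 | 2-aryl-5-ethoxy-3-(triisopropylsilyloxy)cyclohexa-2,4-dien-1-one, same aryl | CCOC1=CC(O[Si](C(C)C)(C(C)C)C(C)C)=C(c2cc(C(=O)O[Si](C(C)C)(C(C)C)C(C)C)cc3CCC(C)(C)Oc23)C(=O)C1 | intermediate
18 | triisopropylsilyl 8-[4-ethoxy-2-hydroxy-6-(triisopropylsilyloxy)phenyl]-2,2-dimethylchroman-6-carboxylate | CCOc1cc(O)c(-c2cc(C(=O)O[Si](C(C)C)(C(C)C)C(C)C)cc3CCC(C)(C)Oc23)c(O[Si](C(C)C)(C(C)C)C(C)C)c1 | intermediate
19 | 8-(4-ethoxy-2,6-dihydroxyphenyl)-2,2-dimethylchroman-6-carboxylic acid | CCOc1cc(O)c(-c2cc(C(=O)O)cc3CCC(C)(C)Oc23)c(O)c1 | intermediate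
20 | difluoroboron chelate of 21 (boron bridges the acetyl oxygen and the neighbouring phenol oxygen) | CCOc1cc(O)c(-c3cc(C(=O)O)cc4CCC(C)(C)Oc34)c2O[B-](F)(F)[O+]=C(C)c12 | intermediate
21 | 8-(3-acetyl-4-ethoxy-2,6-dihydroxyphenyl)-2,2-dimethylchroman-6-carboxylic acid | CCOc1cc(O)c(-c2cc(C(=O)O)cc3CCC(C)(C)Oc23)c(O)c1C(C)=O | intermediate
22 | benzyl 8-[3-acetyl-6-(benzyloxy)-4-ethoxy-2-hydroxyphenyl]-2,2-dimethylchroman-6-carboxylate | CCOc1cc(OCc2ccccc2)c(-c2cc(C(=O)OCc3ccccc3)cc3CCC(C)(C)Oc23)c(O)c1C(C)=O | intermediate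
23 | 4-(benzyloxy)benzaldehyde | O=Cc1ccc(OCc2ccccc2)cc1 | starting material
24 | dipotassium salt of 8-[3-acetyl-6-(benzyloxy)-4-ethoxy-2-hydroxyphenyl]-2,2-dimethylchroman-6-carboxylic acid | [K+].[K+].CCOc1cc(OCc2ccccc2)c(-c2cc(C(=O)[O-])cc3CCC(C)(C)Oc23)c([O-])c1C(C)=O | intermediate
25 | 8-{6-(benzyloxy)-3-[(E)-3-(4-benzyloxyphenyl)prop-2-enoyl]-4-ethoxy-2-hydroxyphenyl}-2,2-dimethylchroman-6-carboxylic acid | CCOc1cc(OCc2ccccc2)c(-c2cc(C(=O)O)cc3CCC(C)(C)Oc23)c(O)c1C(=O)/C=C/c1ccc(OCc2ccccc2)cc1 | intermediate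
26 | 8-[7-(benzyloxy)-2-(4-benzyloxyphenyl)-5-ethoxy-4-oxochroman-8-yl]-2,2-dimethylchroman-6-carboxylic acid (flavanone, racemic) | CCOc1cc(OCc2ccccc2)c(-c2cc(C(=O)O)cc3CCC(C)(C)Oc23)c2OC(c3ccc(OCc4ccccc4)cc3)CC(=O)c12 | intermediate
27 | 8-[7-(benzyloxy)-2-(4-benzyloxyphenyl)-5-ethoxy-4-oxo-4H-chromen-8-yl]-2,2-dimethylchroman-6-carboxylic acid | CCOc1cc(OCc2ccccc2)c(-c2cc(C(=O)O)cc3CCC(C)(C)Oc23)c2oc(-c3ccc(OCc4ccccc4)cc3)cc(=O)c12 | intermediate
28 | 2,4,6-trihydroxyacetophenone | CC(=O)c1c(O)cc(O)cc1O | starting material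
29 | 1-[2,4-bis(benzyloxy)-6-hydroxyphenyl]ethanone | CC(=O)c1c(O)cc(OCc2ccccc2)cc1OCc1ccccc1 | intermediate
30 | 2-acetyl-3,5-bis(benzyloxy)phenyl ester of 27 | CCOc1cc(OCc2ccccc2)c(-c2cc(C(=O)Oc3cc(OCc4ccccc4)cc(OCc4ccccc4)c3C(C)=O)cc3CCC(C)(C)Oc23)c2oc(-c3ccc(OCc4ccccc4)cc3)cc(=O)c12 | intermediate
31 | 1-[2,4-bis(benzyloxy)-6-hydroxyphenyl]-3-{8-[7-(benzyloxy)-2-(4-benzyloxyphenyl)-5-ethoxy-4-oxo-4H-chromen-8-yl]-2,2-dimethylchroman-6-yl}propane-1,3-dione | CCOc1cc(OCc2ccccc2)c(-c2cc(C(=O)CC(=O)c3c(O)cc(OCc4ccccc4)cc3OCc3ccccc3)cc3CCC(C)(C)Oc23)c2oc(-c3ccc(OCc4ccccc4)cc3)cc(=O)c12 | intermediate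
32 | 6-[5,7-bis(benzyloxy)-4-oxo-4H-chromen-2-yl]-8-[7-(benzyloxy)-2-(4-benzyloxyphenyl)-5-ethoxy-4-oxo-4H-chromen-8-yl]-2,2-dimethylchroman | CCOc1cc(OCc2ccccc2)c(-c2cc(-c3cc(=O)c4c(OCc5ccccc5)cc(OCc5ccccc5)cc4o3)cc3CCC(C)(C)Oc23)c2oc(-c3ccc(OCc4ccccc4)cc3)cc(=O)c12 | intermediate
33 | bis(dichloroboron) chelate of 34 (each boron bridges a C5 oxygen and the C4 carbonyl oxygen) | Cl[B-]1(Cl)Oc2cc(OCc3ccccc3)c(-c3cc(-c5cc(=[O+]6)c7c(O[B-]6(Cl)Cl)cc(OCc8ccccc8)cc7o5)cc4CCC(C)(C)Oc34)c3oc(-c4ccc(OCc5ccccc5)cc4)cc(=[O+]1)c23 | intermediate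
34 | 6-[7-(benzyloxy)-5-hydroxy-4-oxo-4H-chromen-2-yl]-8-[7-(benzyloxy)-2-(4-benzyloxyphenyl)-5-hydroxy-4-oxo-4H-chromen-8-yl]-2,2-dimethylchroman | Oc1cc(OCc2ccccc2)c(-c2cc(-c3cc(=O)c4c(O)cc(OCc5ccccc5)cc4o3)cc3CCC(C)(C)Oc23)c2oc(-c3ccc(OCc4ccccc4)cc3)cc(=O)c12 | intermediate
35 | 8-[5,7-dihydroxy-2-(4-hydroxyphenyl)-4-oxo-4H-chromen-8-yl]-6-(5,7-dihydroxy-4-oxo-4H-chromen-2-yl)-2,2-dimethylchroman (CNP0127025.0) | CC1(C)CCc2cc(-c3cc(=O)c4c(O)cc(O)cc4o3)cc(-c3c(O)cc(O)c4c(=O)cc(-c5ccc(O)cc5)oc34)c2O1 | target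

## Step count

- Total steps: 17
- Longest linear sequence: 16 (steps 1–11 and 13–17; step 12 is a one-step branch)

## Steps most likely to fail

**1. Step 6 (key step).** The vinylogous-ester cyclobutenone may open too slowly at temperatures the ynol ether tolerates. O-to-C silyl migration, ketene dimerisation or arrest at the vinylcyclobutenone stage could then overtake the annulation. The ortho-substituted aryl group may also slow the [2+2] addition.

Fallback (sets out from 5, returns at 19): the biaryl bond is made by Suzuki–Miyaura coupling instead of growing ring A. Phloroglucinol is mono-etherified with ethanol and HCl to 5-ethoxybenzene-1,3-diol F1. Both hydroxyls are protected with MOMCl/i-Pr2NEt to give 1-ethoxy-3,5-bis(methoxymethoxy)benzene F2. Lithiation between the two MOM ethers (n-BuLi, THF, 0 °C), followed by 2-isopropoxy-4,4,5,5-tetramethyl-1,3,2-dioxaborolane, gives 2-[4-ethoxy-2,6-bis(methoxymethoxy)phenyl]-4,4,5,5-tetramethyl-1,3,2-dioxaborolane F3. Coupling of F3 with 5 (Pd(OAc)2, SPhos, K3PO4, toluene–water, 90 °C) should give methyl 8-[4-ethoxy-2,6-bis(methoxymethoxy)phenyl]-2,2-dimethylchroman-6-carboxylate F4. HCl in methanol removes the MOM groups to give methyl 8-(4-ethoxy-2,6-dihydroxyphenyl)-2,2-dimethylchroman-6-carboxylate F5, and LiOH saponification gives 19.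

**2. Step 5.** Oxygen transfer to a poorly soluble dilithio species may stay incomplete. The ynolate may also be lost by C-silylation or by hydrolysis of the ynol ether on isolation.

Fallback (sets out from 9, returns at ynolate 11, which is silylated to 12 as in step 5): the ynolate is made by carbenoid rearrangement instead of acetylide oxidation. NBS (2.2 equiv) in aqueous acetonitrile converts the terminal alkyne into 8-(2,2-dibromoacetyl)-2,2-dimethylchroman-6-carboxylic acid F6. LiN(SiMe3)2 (2 equiv, −78 °C) forms the carboxylate enolate, and n-BuLi exchanges one bromine. On warming, the α-bromo enolate carbenoid rearranges with a 1,2-aryl shift to 11; this is the rearrangement that underlies the Kowalski homologation.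

**3. Step 1.** Oligomerisation of isoprene may outrun alkylation of the ester-deactivated phenol, and a second prenylation at C8 may erode the material that does react.

Fallback (sets out from 1, returns at 4): the ring carbon–carbon bond is made by a sigmatropic shift, which does not depend on ring nucleophilicity. Compound 1 is etherified with 3-chloro-3-methylbut-1-yne (CuCl2 cat., DBU, MeCN, 0 °C) to methyl 4-[(2-methylbut-3-yn-2-yl)oxy]benzoate F7. Heating in o-dichlorobenzene at 180 °C (aromatic propargyl Claisen rearrangement, 1,5-hydrogen shift, oxa-six-electron closure) gives methyl 2,2-dimethyl-2H-chromene-6-carboxylate F8. Hydrogenation (H2, 10% Pd/C, EtOAc) gives 4.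

## Further compounds

F1 | step 6 | 5-ethoxybenzene-1,3-diol | CCOc1cc(O)cc(O)c1
F2 | step 6 | 1-ethoxy-3,5-bis(methoxymethoxy)benzene | CCOc1cc(OCOC)cc(OCOC)c1
F3 | step 6 | 2-[4-ethoxy-2,6-bis(methoxymethoxy)phenyl]-4,4,5,5-tetramethyl-1,3,2-dioxaborolane | CCOc1cc(OCOC)c(B2OC(C)(C)C(C)(C)O2)c(OCOC)c1
F4 | step 6 | methyl 8-[4-ethoxy-2,6-bis(methoxymethoxy)phenyl]-2,2-dimethylchroman-6-carboxylate | CCOc1cc(OCOC)c(-c2cc(C(=O)OC)cc3CCC(C)(C)Oc23)c(OCOC)c1
F5 | step 6 | methyl 8-(4-ethoxy-2,6-dihydroxyphenyl)-2,2-dimethylchroman-6-carboxylate | CCOc1cc(O)c(-c2cc(C(=O)OC)cc3CCC(C)(C)Oc23)c(O)c1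
F6 | step 5 | 8-(2,2-dibromoacetyl)-2,2-dimethylchroman-6-carboxylic acid | OC(=O)c1cc(C(=O)C(Br)Br)c2OC(C)(C)CCc2c1
F7 | step 1 | methyl 4-[(2-methylbut-3-yn-2-yl)oxy]benzoate | COC(=O)c1ccc(OC(C)(C)C#C)cc1
F8 | step 1 | methyl 2,2-dimethyl-2H-chromene-6-carboxylate | COC(=O)c1ccc2OC(C)(C)C=Cc2c1
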